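The route rests on building ring C of the middle unit on the bottom unit and not on coupling two flavans. Middle O1 lies between aromatic C8a and C2, while C4 already bears bottom C8; ring C is therefore a 3-aryl-indan-1-one with one oxygen inserted. The key Baeyer–Villiger step forms O1–C8a and O1–C2 in one operation and turns the cyclopentanone into the six-membered lactone without touching the C4 stereocentre. Its precursor is a fully benzylated (3R)-3-aryl-4,6-bis(benzyloxy)indan-1-one whose aryl group is C8 of epigallocatechin. C2 and C3 are then grown from the lactone, and the top unit is added by a C4-cation coupling.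

Key step: step 8

Assumption: in step 7 the (R)-ligand is taken to give the (3R)-indanone; should the first run show the opposite sense, its antipode is used with no other change.

In the names below, "hexa-O-benzylepigallocatechin-8-yl" means (2R,3R)-3,5,7-tris(benzyloxy)-2-[3,4,5-tris(benzyloxy)phenyl]chroman-8-yl.

Step 1
Reactants: 1 (−)-epigallocatechin
Product: 2 5,7,3',4',5'-penta-O-benzyl-(−)-epigallocatechin
Conditions: BnBr, K2CO3, DMF, 0 °C → rt, Ar
Reagents that add atoms: benzyl bromide BrCc1ccccc1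
Why: Williamson etherification in which carbonate deprotonates only the five phenols, so the secondary C3 hydroxyl stays free and C2/C3 keep their configuration.

Step 2
Reactants: 2 5,7,3',4',5'-penta-O-benzyl-(−)-epigallocatechin
Product: 3 3,5,7,3',4',5'-hexa-O-benzyl-(−)-epigallocatechin
Conditions: NaH, BnBr, Bu4NI (cat.), DMF, 0 °C → rt
Reagents that add atoms: benzyl bromide BrCc1ccccc1
Why: Williamson etherification of the secondary alkoxide; with every phenol already capped no quinone-methide pathway is open for C2 epimerisation.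

Step 3
Reactants: 3 3,5,7,3',4',5'-hexa-O-benzyl-(−)-epigallocatechin
Product: 4 8-bromo-3,5,7,3',4',5'-hexa-O-benzylepigallocatechin
Conditions: NBS (1 equiv), CH2Cl2, −78 → 0 °C
Reagents that add atoms: N-bromosuccinimide O=C1CCC(=O)N1Br
Why: Electrophilic aromatic bromination of benzylated flavan-3-ols takes place at C8, the most nucleophilic position of the phloroglucinol-type ring A, when one equivalent of NBS is used cold.

Step 4
Reactants: 4 8-bromo-3,5,7,3',4',5'-hexa-O-benzylepigallocatechin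
Product: 6 3,5,7,3',4',5'-hexa-O-benzylepigallocatechin-8-carbaldehyde, via 8-lithio arene 5 (not isolated)
Conditions: n-BuLi, THF, −78 °C; DMF, −78 → 0 °C; H2O
Reagents that add atoms: N,N-dimethylformamide CN(C)C=O
Why: Bromine–lithium exchange is faster than any attack on the benzyl ethers at −78 °C, and formylation of the aryllithium with DMF (Bouveault aldehyde synthesis) places the carbonyl carbon on C8.

Step 5
Reactants: 7 3',5'-bis(benzyloxy)acetophenone
Product: 8 2'-bromo-3',5'-bis(benzyloxy)acetophenone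
Conditions: NBS, MeCN, 0 °C → rt, dark
Reagents that add atoms: N-bromosuccinimide O=C1CCC(=O)N1Br
Why: Electrophilic aromatic bromination at the position ortho to the acetyl group, which is ortho and para to the two ether oxygens (C2 and C6 are equivalent), is preferred over the position flanked by both ethers and over ketone α-bromination without acid or light.

Step 6
Reactants: 6 3,5,7,3',4',5'-hexa-O-benzylepigallocatechin-8-carbaldehyde; 8 2'-bromo-3',5'-bis(benzyloxy)acetophenone
Product: 9 (E)-1-[2-bromo-3,5-bis(benzyloxy)phenyl]-3-(hexa-O-benzylepigallocatechin-8-yl)prop-2-en-1-one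
Conditions: KOH, EtOH/THF, rt → 40 °C
Reagents that add atoms: none
Why: Claisen–Schmidt condensation in which the aldehyde cannot enolise, the methyl ketone enolate adds, and E1cB loss of water gives the conjugated E-enone.

Step 7
Reactants: 9 (E)-1-[2-bromo-3,5-bis(benzyloxy)phenyl]-3-(hexa-O-benzylepigallocatechin-8-yl)prop-2-en-1-one
Product: 10 (3R)-4,6-bis(benzyloxy)-3-(hexa-O-benzylepigallocatechin-8-yl)indan-1-one
Conditions: Pd(OAc)2 (cat.), (R)-3,5-Xyl-MeO-BIPHEP (cat.), HCO2H, i-Pr2NEt, ethylene glycol/1,4-dioxane, 80 °C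
Reagents that add atoms: none
Why: Asymmetric intramolecular reductive Heck reaction in which zerovalent palladium inserts into the C–Br bond, the aryl group adds to the enone β-carbon in a 5-endo carbopalladation, the palladium enolate is protonated and formate regenerates the catalyst, the chiral bisphosphine choosing the enone face and thereby the C3 configuration.

Step 8
Reactants: 10 (3R)-4,6-bis(benzyloxy)-3-(hexa-O-benzylepigallocatechin-8-yl)indan-1-one
Product: 11 (4R)-5,7-bis(benzyloxy)-4-(hexa-O-benzylepigallocatechin-8-yl)chroman-2-one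
Conditions: mCPBA, NaHCO3, CH2Cl2, 0 °C → rt, dark
Reagents that add atoms: m-chloroperbenzoic acid OOC(=O)c1cccc(Cl)c1
Why: Baeyer–Villiger oxidation: the peracid adds to the ketone, which is not deactivated because both benzyloxy groups are meta to the carbonyl-bearing carbon, and the tetrahedral Criegee adduct rearranges with a 1,2-shift of aromatic C7a from carbon to oxygen as m-chlorobenzoate leaves. The closest known reaction is the peracid oxidation of 1-indanones, 3-aryl-1-indanones included, to 3,4-dihydrocoumarins. No ring is closed by a cyclisation; the five-membered carbocycle is enlarged to the six-membered lactone of ring C by insertion of O1 between C8a and C2 (ring expansion through a 1,2-shift). No stereocentre is formed, and the indanone C3 centre, which is β to the carbonyl and not part of the migrating bond, is carried over unchanged as C4. The step needs aryl-over-methylene migration, which rests on the higher migratory aptitude of an sp2 carbon that can bridge in a phenonium-like transition state compared with an unactivated primary CH2, and ketone-over-arene chemoselectivity, which rests on the absence of any free phenol (all are benzyl ethers), on the hydrogencarbonate buffer that keeps the peracid from being acid-activated, and on low temperature.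

Step 9
Reactants: 11 (4R)-5,7-bis(benzyloxy)-4-(hexa-O-benzylepigallocatechin-8-yl)chroman-2-one
Product: 13 (4R)-5,7-bis(benzyloxy)-4-(hexa-O-benzylepigallocatechin-8-yl)-4H-chromen-2-yl diphenyl phosphate, via potassium lactone enolate 12 (not isolated)
Conditions: KN(SiMe3)2, (PhO)2P(O)Cl, THF/DMPU, −78 °C
Reagents that add atoms: diphenyl chlorophosphate O=P(Cl)(Oc1ccccc1)Oc1ccccc1
Why: Ketene acetal phosphate formation in which the potassium enolate, made at the only acidic position C3 and trapped at −78 °C before it can fragment to a ketene, is phosphorylated on oxygen while C4 is not involved.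

Step 10
Reactants: 13 (4R)-5,7-bis(benzyloxy)-4-(hexa-O-benzylepigallocatechin-8-yl)-4H-chromen-2-yl diphenyl phosphate
Product: 14 (4R)-5,7-bis(benzyloxy)-4-(hexa-O-benzylepigallocatechin-8-yl)-4H-chromene
Conditions: Pd(PPh3)4 (cat.), Bu3SnH, THF, rt
Reagents that add atoms: none
Why: Palladium-catalysed reduction of an enol phosphate (insertion of zerovalent palladium into the C–O bond, hydride transfer from tin, C–H reductive elimination), known for lactone-derived enol triflates and phosphates, gives the cyclic enol ether with C4 untouched.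

Step 11
Reactants: 15 5-bromopyrogallol
Product: 16 5-bromo-1,2,3-tris(benzyloxy)benzene
Conditions: BnBr, K2CO3, DMF, rt, Ar
Reagents that add atoms: benzyl bromide BrCc1ccccc1
Why: Williamson etherification of the three phenols; the aryl bromide is inert to carbonate and benzyl bromide.

Step 12
Reactants: 14 (4R)-5,7-bis(benzyloxy)-4-(hexa-O-benzylepigallocatechin-8-yl)-4H-chromene; 16 5-bromo-1,2,3-tris(benzyloxy)benzene
Product: 20 (2R,3R,4R)-5,7-bis(benzyloxy)-2-[3,4,5-tris(benzyloxy)phenyl]-4-(hexa-O-benzylepigallocatechin-8-yl)chroman-3-ol, via aryllithium 17 (not isolated), via triarylalane 18 (not isolated), via chromene 2,3-epoxide 19 (not isolated)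
Conditions: 16, n-BuLi, Et2O, −78 °C; AlCl3 (0.33 equiv), −78 → 0 °C; separately 14, DMDO, acetone/CH2Cl2, −78 → 0 °C, solvent removed cold; alane solution added, toluene, −78 → 0 °C; aq. potassium sodium tartrate
Reagents that add atoms: dimethyldioxirane CC1(C)OO1
Why: Enol ether epoxidation followed by syn-selective epoxide opening with an organoaluminium reagent, as known for glycal epoxides giving 1,2-cis C-aryl glycosides: DMDO attacks the C2=C3 bond anti to the pseudoaxial C4 aryl group (setting C3), and the aluminium bound to the epoxide oxygen opens the C2–O bond and hands an aryl group to C2 on that same face (setting C2 cis to O-3 and trans to the C4 aryl).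

Step 13
Reactants: 20 (2R,3R,4R)-5,7-bis(benzyloxy)-2-[3,4,5-tris(benzyloxy)phenyl]-4-(hexa-O-benzylepigallocatechin-8-yl)chroman-3-ol; 21 3,4,5-tris(benzyloxy)benzoic acid
Product: 22 3-O-[3,4,5-tris(benzyloxy)benzoyl] ester of 20
Conditions: DCC, DMAP, CH2Cl2, rt
Reagents that add atoms: none
Why: Steglich esterification of the single free hydroxyl group; no stereocentre is touched.

Step 14
Reactants: 4 8-bromo-3,5,7,3',4',5'-hexa-O-benzylepigallocatechin
Product: 23 8-bromo-3,5,7,3',4',5'-hexa-O-benzyl-4β-(2-ethoxyethoxy)epigallocatechin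
Conditions: DDQ, 2-ethoxyethanol, CH2Cl2, rt
Reagents that add atoms: 2-ethoxyethanol CCOCCO
Why: Benzylic oxidation by hydride abstraction with DDQ gives the C4 cation stabilised by the 5,7-dialkoxy ring A, which the alcohol captures anti to the axial 3-benzyloxy group (4β ether).

Step 15
Reactants: 22 3-O-[3,4,5-tris(benzyloxy)benzoyl] ester of 20; 23 8-bromo-3,5,7,3',4',5'-hexa-O-benzyl-4β-(2-ethoxyethoxy)epigallocatechin
Product: 24 perbenzylated 8-bromo trimer (top unit 4β-linked to C8 of the middle ring A)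
Conditions: TMSOTf (cat.), CH2Cl2, −78 → −40 °C; Et3N
Reagents that add atoms: none
Why: Lewis-acid-promoted Friedel–Crafts alkylation (the usual flavan C4-cation coupling) in which TMSOTf ionises the C4 ether, C8 of the middle ring A (the most nucleophilic free arene position of 22) attacks anti to the axial 3-benzyloxy group to set the 4β configuration, and the C8 bromine of 23 prevents self-condensation and over-reaction.

Step 16
Reactants: 24 perbenzylated 8-bromo trimer
Product: 25 CNP0278699.1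
Conditions: H2 (1 atm), Pd(OH)2/C, Et3N (2 equiv), THF/MeOH/H2O, rt
Reagents that add atoms: none
Why: Catalytic hydrogenolysis cleaves all twenty benzyl ethers and the aryl C–Br bond while triethylamine scavenges HBr, so the gallate ester, the acid-labile interflavan bonds and all stereocentres persist.

Compound list
1 | (−)-epigallocatechin, (2R,3R) | O[C@@H]1Cc2c(O)cc(O)cc2O[C@@H]1c1cc(O)c(O)c(O)c1 | starting material
2 | 5,7,3',4',5'-penta-O-benzyl-(−)-epigallocatechin, (2R,3R), free 3-OH | O[C@@H]1Cc2c(OCc9ccccc9)cc(OCc9ccccc9)cc2O[C@@H]1c1cc(OCc9ccccc9)c(OCc9ccccc9)c(OCc9ccccc9)c1 | intermediate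
3 | 3,5,7,3',4',5'-hexa-O-benzyl-(−)-epigallocatechin, (2R,3R) | c1c(OCc9ccccc9)cc(OCc9ccccc9)c2c1O[C@H](c1cc(OCc9ccccc9)c(OCc9ccccc9)c(OCc9ccccc9)c1)[C@H](OCc9ccccc9)C2 | intermediate
4 | 8-bromo-3,5,7,3',4',5'-hexa-O-benzylepigallocatechin, (2R,3R) | Brc1c(OCc9ccccc9)cc(OCc9ccccc9)c2c1O[C@H](c1cc(OCc9ccccc9)c(OCc9ccccc9)c(OCc9ccccc9)c1)[C@H](OCc9ccccc9)C2 | intermediate
5 | 8-lithio-3,5,7,3',4',5'-hexa-O-benzylepigallocatechin | [Li]c1c(OCc9ccccc9)cc(OCc9ccccc9)c2c1O[C@H](c1cc(OCc9ccccc9)c(OCc9ccccc9)c(OCc9ccccc9)c1)[C@H](OCc9ccccc9)C2 | intermediate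
6 | 3,5,7,3',4',5'-hexa-O-benzylepigallocatechin-8-carbaldehyde | O=Cc1c(OCc9ccccc9)cc(OCc9ccccc9)c2c1O[C@H](c1cc(OCc9ccccc9)c(OCc9ccccc9)c(OCc9ccccc9)c1)[C@H](OCc9ccccc9)C2 | intermediate
7 | 3',5'-bis(benzyloxy)acetophenone | CC(=O)c1cc(OCc9ccccc9)cc(OCc9ccccc9)c1 | starting material
8 | 2'-bromo-3',5'-bis(benzyloxy)acetophenone | CC(=O)c1cc(OCc9ccccc9)cc(OCc9ccccc9)c1Br | intermediate
9 | (E)-1-[2-bromo-3,5-bis(benzyloxy)phenyl]-3-(hexa-O-benzylepigallocatechin-8-yl)prop-2-en-1-one | O=C(/C=C/c1c(OCc9ccccc9)cc(OCc9ccccc9)c2c1O[C@H](c1cc(OCc9ccccc9)c(OCc9ccccc9)c(OCc9ccccc9)c1)[C@H](OCc9ccccc9)C2)c1cc(OCc9ccccc9)cc(OCc9ccccc9)c1Br | intermediate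
10 | (3R)-4,6-bis(benzyloxy)-3-(hexa-O-benzylepigallocatechin-8-yl)indan-1-one | O=C1C[C@@H](c2c(OCc9ccccc9)cc(OCc9ccccc9)c3c2O[C@H](c2cc(OCc9ccccc9)c(OCc9ccccc9)c(OCc9ccccc9)c2)[C@H](OCc9ccccc9)C3)c2c(OCc9ccccc9)cc(OCc9ccccc9)cc21 | intermediate
11 | (4R)-5,7-bis(benzyloxy)-4-(hexa-O-benzylepigallocatechin-8-yl)chroman-2-one | O=C1C[C@@H](c2c(OCc9ccccc9)cc(OCc9ccccc9)c3c2O[C@H](c2cc(OCc9ccccc9)c(OCc9ccccc9)c(OCc9ccccc9)c2)[C@H](OCc9ccccc9)C3)c2c(OCc9ccccc9)cc(OCc9ccccc9)cc2O1 | intermediate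
12 | potassium enolate of lactone 11 | [K+].[O-]C1=C[C@@H](c2c(OCc9ccccc9)cc(OCc9ccccc9)c3c2O[C@H](c2cc(OCc9ccccc9)c(OCc9ccccc9)c(OCc9ccccc9)c2)[C@H](OCc9ccccc9)C3)c2c(OCc9ccccc9)cc(OCc9ccccc9)cc2O1 | intermediate
13 | (4R)-5,7-bis(benzyloxy)-4-(hexa-O-benzylepigallocatechin-8-yl)-4H-chromen-2-yl diphenyl phosphate | O=P(Oc1ccccc1)(Oc1ccccc1)OC1=C[C@@H](c2c(OCc9ccccc9)cc(OCc9ccccc9)c3c2O[C@H](c2cc(OCc9ccccc9)c(OCc9ccccc9)c(OCc9ccccc9)c2)[C@H](OCc9ccccc9)C3)c2c(OCc9ccccc9)cc(OCc9ccccc9)cc2O1 | intermediate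
14 | (4R)-5,7-bis(benzyloxy)-4-(hexa-O-benzylepigallocatechin-8-yl)-4H-chromene | C1=C[C@@H](c2c(OCc9ccccc9)cc(OCc9ccccc9)c3c2O[C@H](c2cc(OCc9ccccc9)c(OCc9ccccc9)c(OCc9ccccc9)c2)[C@H](OCc9ccccc9)C3)c2c(OCc9ccccc9)cc(OCc9ccccc9)cc2O1 | intermediate
15 | 5-bromopyrogallol (5-bromobenzene-1,2,3-triol) | Oc1cc(Br)cc(O)c1O | starting material
16 | 5-bromo-1,2,3-tris(benzyloxy)benzene | Brc1cc(OCc9ccccc9)c(OCc9ccccc9)c(OCc9ccccc9)c1 | intermediate
17 | 3,4,5-tris(benzyloxy)phenyllithium | [Li]c1cc(OCc9ccccc9)c(OCc9ccccc9)c(OCc9ccccc9)c1 | intermediate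
18 | tris[3,4,5-tris(benzyloxy)phenyl]aluminium | [Al](c1cc(OCc9ccccc9)c(OCc9ccccc9)c(OCc9ccccc9)c1)(c1cc(OCc9ccccc9)c(OCc9ccccc9)c(OCc9ccccc9)c1)c1cc(OCc9ccccc9)c(OCc9ccccc9)c(OCc9ccccc9)c1 | intermediate
19 | 2,3-epoxide of chromene 14, epoxide oxygen on the face opposite to the C4 aryl group | [C@H]1(c2c(OCc9ccccc9)cc(OCc9ccccc9)c3c2O[C@H](c2cc(OCc9ccccc9)c(OCc9ccccc9)c(OCc9ccccc9)c2)[C@H](OCc9ccccc9)C3)c2c(OCc9ccccc9)cc(OCc9ccccc9)cc2O[C@@H]2O[C@H]12 | intermediate
20 | (2R,3R,4R)-5,7-bis(benzyloxy)-2-[3,4,5-tris(benzyloxy)phenyl]-4-(hexa-O-benzylepigallocatechin-8-yl)chroman-3-ol (2,3-cis, 3,4-trans, 4β→8 linked dimer) | O[C@@H]1[C@@H](c2c(OCc9ccccc9)cc(OCc9ccccc9)c3c2O[C@H](c2cc(OCc9ccccc9)c(OCc9ccccc9)c(OCc9ccccc9)c2)[C@H](OCc9ccccc9)C3)c2c(OCc9ccccc9)cc(OCc9ccccc9)cc2O[C@@H]1c1cc(OCc9ccccc9)c(OCc9ccccc9)c(OCc9ccccc9)c1 | intermediate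
21 | 3,4,5-tris(benzyloxy)benzoic acid | OC(=O)c1cc(OCc9ccccc9)c(OCc9ccccc9)c(OCc9ccccc9)c1 | starting material
22 | 3-O-[3,4,5-tris(benzyloxy)benzoyl] ester of 20 | O=C(O[C@@H]1[C@@H](c2c(OCc9ccccc9)cc(OCc9ccccc9)c3c2O[C@H](c2cc(OCc9ccccc9)c(OCc9ccccc9)c(OCc9ccccc9)c2)[C@H](OCc9ccccc9)C3)c2c(OCc9ccccc9)cc(OCc9ccccc9)cc2O[C@@H]1c1cc(OCc9ccccc9)c(OCc9ccccc9)c(OCc9ccccc9)c1)c1cc(OCc9ccccc9)c(OCc9ccccc9)c(OCc9ccccc9)c1 | intermediate
23 | 8-bromo-3,5,7,3',4',5'-hexa-O-benzyl-4β-(2-ethoxyethoxy)epigallocatechin (C4 ether trans to O-3) | CCOCCO[C@H]1c2c(OCc9ccccc9)cc(OCc9ccccc9)c(Br)c2O[C@H](c2cc(OCc9ccccc9)c(OCc9ccccc9)c(OCc9ccccc9)c2)[C@@H]1OCc9ccccc9 | intermediate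
24 | perbenzylated 8-bromo trimer: 22 bearing at C8 of its middle ring A the 4β-linked 8-bromo-hexa-O-benzylepigallocatechin-4-yl unit | O=C(O[C@@H]1[C@@H](c2c(OCc9ccccc9)cc(OCc9ccccc9)c3c2O[C@H](c2cc(OCc9ccccc9)c(OCc9ccccc9)c(OCc9ccccc9)c2)[C@H](OCc9ccccc9)C3)c2c(OCc9ccccc9)cc(OCc9ccccc9)c([C@H]3c4c(OCc9ccccc9)cc(OCc9ccccc9)c(Br)c4O[C@H](c4cc(OCc9ccccc9)c(OCc9ccccc9)c(OCc9ccccc9)c4)[C@@H]3OCc9ccccc9)c2O[C@@H]1c1cc(OCc9ccccc9)c(OCc9ccccc9)c(OCc9ccccc9)c1)c1cc(OCc9ccccc9)c(OCc9ccccc9)c(OCc9ccccc9)c1 | intermediate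
25 | CNP0278699.1, epigallocatechin-(4β→8)-epigallocatechin 3-O-gallate-(4β→8)-epigallocatechin | O=C(O[C@@H]1[C@@H](c2c(O)cc(O)c3c2O[C@H](c2cc(O)c(O)c(O)c2)[C@H](O)C3)c2c(O)cc(O)c([C@H]3c4c(O)cc(O)cc4O[C@H](c4cc(O)c(O)c(O)c4)[C@@H]3O)c2O[C@@H]1c1cc(O)c(O)c(O)c1)c1cc(O)c(O)c(O)c1 | target

Total step count: 16. Longest linear sequence: 13 steps (1, 2, 3, 4, 6, 7, 8, 9, 10, 12, 13, 15, 16).

Steps most likely to fail

Step 8. Oxygen transfer from the peracid to the electron-rich benzyloxy arenes may outrun Criegee adduct formation at the hindered ketone, and migration of the C2 methylene may compete with that of the aryl carbon, whose two meta ethers lower its aptitude. The fallback gives up oxygen insertion. Setting out from bromide 4, lithiation to 5 and trapping with 2-isopropoxy-4,4,5,5-tetramethyl-1,3,2-dioxaborolane would give the C8 pinacol boronate F1. A rhodium-catalysed asymmetric conjugate addition (Rh(acac)(C2H4)2, (S)-SEGPHOS, aq. KOH, 1,4-dioxane, 60 °C) of F1 to 5,7-bis(benzyloxy)coumarin F2 (from commercial 5,7-dihydroxycoumarin, BnBr, K2CO3) would then give the lactone with the ligand setting C4. The route is rejoined at 11.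

Step 12. The Lewis acidic alane may ionise the epoxide and a 1,2-hydride shift to a chroman-3-one may follow before aryl transfer, or the aryl group may be delivered without facial control.

Step 7. Facial discrimination in the migratory insertion may be weak because the β-aryl group of the enone carries two ortho substituents. Setting out from 9, a reductive Heck cyclisation without chiral ligand (Pd(OAc)2, PPh3, HCO2Na, DMF, 100 °C) would give 10 mixed with its C3 epimer F3. The mixture would be dehydrogenated in one pot (LDA; N-tert-butylbenzenesulfinimidoyl chloride, THF, −78 °C) to the single indenone F4. A copper hydride conjugate reduction (Cu(OAc)2, enantiopure DTBM-SEGPHOS, (EtO)2MeSiH, t-BuOH, toluene, 0 °C) would then set C3 under catalyst control and return 10.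

Further compounds
F1 | step 8 | 2-(hexa-O-benzylepigallocatechin-8-yl)-4,4,5,5-tetramethyl-1,3,2-dioxaborolane | CC1(C)OB(OC1(C)C)c1c(OCc9ccccc9)cc(OCc9ccccc9)c2c1O[C@H](c1cc(OCc9ccccc9)c(OCc9ccccc9)c(OCc9ccccc9)c1)[C@H](OCc9ccccc9)C2
F2 | step 8 | 5,7-bis(benzyloxy)coumarin | O=C1C=Cc2c(OCc9ccccc9)cc(OCc9ccccc9)cc2O1
F3 | step 7 | (3S)-4,6-bis(benzyloxy)-3-(hexa-O-benzylepigallocatechin-8-yl)indan-1-one (C3 epimer of 10) | O=C1C[C@H](c2c(OCc9ccccc9)cc(OCc9ccccc9)c3c2O[C@H](c2cc(OCc9ccccc9)c(OCc9ccccc9)c(OCc9ccccc9)c2)[C@H](OCc9ccccc9)C3)c2c(OCc9ccccc9)cc(OCc9ccccc9)cc21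
F4 | step 7 | 4,6-bis(benzyloxy)-3-(hexa-O-benzylepigallocatechin-8-yl)inden-1-one | O=C1C=C(c2c(OCc9ccccc9)cc(OCc9ccccc9)c3c2O[C@H](c2cc(OCc9ccccc9)c(OCc9ccccc9)c(OCc9ccccc9)c2)[C@H](OCc9ccccc9)C3)c2c(OCc9ccccc9)cc(OCc9ccccc9)cc21
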